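## Retrosynthetic overview

1. The 1,3-diaxial CH2OH / tertiary OH pair of the hydrindane is carried as a C3a–CH2–O–C7 ether bridge (oxidised to the lactone, then reduced); the tertiary acetate comes from a tertiary boronic ester.
2. Ring A (formed last): a bromonium ion closes onto the exo-methylene carbon of a vinyl boronate complex; the anti 1,2-shift from boron joins the two halves and fixes C-1 and C-4 of ring A.
3. Cyclopentane (formed second): 5-exo carbolithiation of a vinyl group by a 2-lithioethyl arm, trapped as a pinacol boronate.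
4. Bromocyclohexane of the hydrindane (formed first): enantiospecific bromonium–olefin cyclisation, terminated by the oxygen of a spiro-oxolane (tricyclic oxonium ion), which iodide then opens.
5. Building blocks: methyl geranate, oxolan-3-one and 6-methylhept-5-en-2-one; both C–Br centres come from Shi epoxides by SN2 bromide opening.

Assumption: methyl (2E)-geranate, oxolan-3-one and the D-fructose-derived Shi ketone are bought; "hydrindane numbering" below is that of the target (C-1 side chain, C-3a angular carbon, C-4 bromide, C-7 carbinol, C-7a ring-fusion CH).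

## Route

Step 1
Reactants: 1 6-methylhept-5-en-2-one
Product: 2 (R)-4-(3,3-dimethyloxiran-2-yl)butan-2-one
Conditions: D-fructose-derived Shi ketone (0.3 equiv), KHSO5 (as 2KHSO5·KHSO4·K2SO4), K2CO3, Bu4NHSO4, MeCN/CH2(OMe)2/aq. Na2B4O7 buffer, 0 °C
Reagents that add atoms: potassium peroxymonosulfate, [K+].[O-]S(=O)(=O)OO
Why: Shi asymmetric epoxidation; the chiral dioxirane attacks the trisubstituted olefin through the spiro transition state and gives the (R)-configured CH–O carbon that becomes the ring-A C–Br centre.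

Step 2
Reactants: 2 (R)-4-(3,3-dimethyloxiran-2-yl)butan-2-one
Product: 4 4-[(2R)-3,3-dimethyloxiran-2-yl]but-1-en-2-yl trifluoromethanesulfonate, via lithium enolate 3 (not isolated)
Conditions: LiN(iPr)2, THF, −78 °C; then PhNTf2, −78 to 0 °C
Reagents that add atoms: N-phenylbis(trifluoromethanesulfonimide), O=S(=O)(N(c1ccccc1)S(=O)(=O)C(F)(F)F)C(F)(F)F
Why: kinetic deprotonation at the methyl group and O-sulfonylation of the terminal enolate (enol triflate formation); no stereocentre is touched.

Step 3
Reactants: 4 4-[(2R)-3,3-dimethyloxiran-2-yl]but-1-en-2-yl trifluoromethanesulfonate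
Product: 5 tributyl{4-[(2R)-3,3-dimethyloxiran-2-yl]but-1-en-2-yl}stannane
Conditions: (Bu3Sn)2, Pd(PPh3)4 (5 mol %), LiCl, THF, 65 °C
Reagents that add atoms: hexabutylditin, CCCC[Sn](CCCC)(CCCC)[Sn](CCCC)(CCCC)CCCC
Why: palladium-catalysed coupling of an alkenyl triflate with a distannane (Stille-type stannylation); the epoxide is inert to zerovalent palladium here.

Step 4
Reactants: 5 tributyl{4-[(2R)-3,3-dimethyloxiran-2-yl]but-1-en-2-yl}stannane
Product: 6 (3S)-3-bromo-2-methyl-6-(tributylstannyl)hept-6-en-2-ol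
Conditions: Li2NiBr4, THF, 0 to 20 °C; aq. NaH2PO4/Na2HPO4 work-up
Reagents that add atoms: dilithium tetrabromonickelate, [Li+].[Li+].[Ni+2].[Br-].[Br-].[Br-].[Br-]
Why: SN2 opening of the epoxide by soft bromide at the less substituted carbon with inversion, (R)-C–O to (S)-C–Br, leaving the tertiary alcohol as the latent leaving group.

Step 5
Reactants: 7 methyl (2E)-3,7-dimethylocta-2,6-dienoate (methyl geranate)
Product: 9 methyl (2E)-6-hydroxy-3-methylhex-2-enoate, via aldehyde 8 (not isolated)
Conditions: O3, CH2Cl2/MeOH, −78 °C (indicator end point); then NaBH4, −78 to 0 °C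
Reagents that add atoms: ozone, [O-][O+]=O
Why: chemoselective ozonolysis of the electron-rich trisubstituted olefin (the conjugated enoate reacts far more slowly) with reductive work-up; the (E)-enoate geometry is kept.

Step 6
Reactants: 9 methyl (2E)-6-hydroxy-3-methylhex-2-enoate
Product: 10 methyl (2E)-6-iodo-3-methylhex-2-enoate
Conditions: I-I, PPh3, imidazole, CH2Cl2, 0 to 20 °C
Reagents that add atoms: iodine, I-I
Why: Appel-type iodination of a primary alcohol (SN2 on the alkoxyphosphonium ion).

Step 7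
Reactants: 10 methyl (2E)-6-iodo-3-methylhex-2-enoate
Product: 11 [(4E)-6-methoxy-4-methyl-6-oxohex-4-en-1-yl]triphenylphosphonium iodide
Conditions: PPh3, MeCN, 80 °C
Reagents that add atoms: triphenylphosphine, c1ccc(cc1)P(c1ccccc1)c1ccccc1
Why: SN2 quaternisation of the primary iodide.

Step 8
Reactants: 11 [(4E)-6-methoxy-4-methyl-6-oxohex-4-en-1-yl]triphenylphosphonium iodide; 12 oxolan-3-one (dihydrofuran-3(2H)-one)
Product: 14 methyl (2E,6Z)-3-methyl-6-(oxolan-3-ylidene)hex-2-enoate, via ylide 13 (not isolated)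
Conditions: NaN(SiMe3)2, THF, −78 °C; then 12, −78 to 20 °C
Reagents that add atoms: none
Why: Wittig olefination; unstabilised ylides add to α-alkoxy ketones so that the O–CH2 carbon ends cis to the ylide chain (the (Z)-selective Wittig of α-alkoxy ketones), the geometry that later puts the O–CH2 arm axial.

Step 9
Reactants: 14 methyl (2E,6Z)-3-methyl-6-(oxolan-3-ylidene)hex-2-enoate
Product: 15 methyl (2E)-3-methyl-5-[(2R,3S)-1,5-dioxaspiro[2.4]heptan-2-yl]pent-2-enoate
Conditions: D-fructose-derived Shi ketone (0.3 equiv), KHSO5 (as 2KHSO5·KHSO4·K2SO4), K2CO3, Bu4NHSO4, MeCN/CH2(OMe)2/aq. Na2B4O7 buffer, 0 °C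
Reagents that add atoms: potassium peroxymonosulfate, [K+].[O-]S(=O)(=O)OO
Why: Shi epoxidation; only the electron-rich alkylidene-oxolane reacts (the enoate is inert to the electrophilic dioxirane), and the same facial preference as in step 1 gives the (R)-CH–O carbon while the syn addition keeps the olefin geometry.

Step 10
Reactants: 15 methyl (2E)-3-methyl-5-[(2R,3S)-1,5-dioxaspiro[2.4]heptan-2-yl]pent-2-enoate
Product: 16 methyl (2E,6S)-6-bromo-6-[(3S)-3-hydroxyoxolan-3-yl]-3-methylhex-2-enoate
Conditions: Li2NiBr4, THF, 0 to 20 °C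
Reagents that add atoms: dilithium tetrabromonickelate, [Li+].[Li+].[Ni+2].[Br-].[Br-].[Br-].[Br-]
Why: SN2 epoxide opening by bromide at the secondary carbon with inversion (the spiro carbon, flanked by a β-oxygen, resists ionisation), giving the anti bromohydrin that encodes one enantiomer of the bromonium ion.

Step 11
Reactants: 16 methyl (2E,6S)-6-bromo-6-[(3S)-3-hydroxyoxolan-3-yl]-3-methylhex-2-enoate
Product: 19 methyl (1S,2S,5R,8S)-2-bromo-1-(2-iodoethyl)-5-methyl-6-oxabicyclo[3.2.1]octane-8-carboxylate, via tertiary triflate 17 (not isolated), via tricyclic oxonium triflate 18 (not isolated)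
Conditions: Tf2O (1.1 equiv), 2,6-di-tert-butyl-4-methylpyridine, CH2Cl2, −78 to −30 °C; then Bu4NI (3 equiv), −30 to 0 °C
Reagents that add atoms: tetrabutylammonium iodide, CCCC[N+](CCCC)(CCCC)CCCC.[I-]
Why: Proposed new method: O-triflation of the tertiary alcohol lets the β-bromine expel triflate to give a single enantiomer of the bromonium ion, the (E)-enoate C2=C3 bond attacks it through a chair (Br and ester equatorial, O–CH2 arm axial), the tertiary cation is captured by the 1,3-diaxially placed oxolane oxygen, and iodide opens the tricyclic oxonium ion at its unhindered primary CH2, which sets four stereocentres; the closest known types are enantiospecific bromonium generation from bromohydrin derivatives, bromonium-initiated polyene cyclisation (enoate termination as in the acid cyclisation of geranic and farnesic esters) and oxonium-ion ring opening.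

Step 12
Reactants: 19 methyl (1S,2S,5R,8S)-2-bromo-1-(2-iodoethyl)-5-methyl-6-oxabicyclo[3.2.1]octane-8-carboxylate
Product: 20 (1S,2S,5R,8S)-2-bromo-1-(2-iodoethyl)-5-methyl-6-oxabicyclo[3.2.1]octane-8-carbaldehyde
Conditions: iBu2AlH (1.15 equiv), CH2Cl2, −78 °C; MeOH, then aq. KNaC4H4O6
Reagents that add atoms: none
Why: partial reduction of the ester by iBu2AlH; the β-ether oxygen chelates the tetrahedral aluminate and holds it at the aldehyde stage, and the equatorial CHO is the stable epimer.

Step 13
Reactants: 20 (1S,2S,5R,8S)-2-bromo-1-(2-iodoethyl)-5-methyl-6-oxabicyclo[3.2.1]octane-8-carbaldehyde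
Product: 21 (1S,2S,5R,8S)-2-bromo-8-ethenyl-1-(2-iodoethyl)-5-methyl-6-oxabicyclo[3.2.1]octane
Conditions: Ph3PCH3Br, KN(SiMe3)2, THF, 0 °C; then 20, −78 to 0 °C
Reagents that add atoms: methyltriphenylphosphonium bromide, C[P+](c1ccccc1)(c1ccccc1)c1ccccc1.[Br-]
Why: Wittig methylenation, faster at −78 °C than enolisation of the hindered aldehyde or alkylation of the ylide by the primary iodide.

Step 14
Reactants: 21 (1S,2S,5R,8S)-2-bromo-8-ethenyl-1-(2-iodoethyl)-5-methyl-6-oxabicyclo[3.2.1]octane
Product: 24 pinacol boronate of the bridged hydrindane (hydrindane of 32 with the 3a-CH2–O–C7 ether bridge and B(pin) on the 1-CH2 group; every stereocentre arranged as in 32), via alkyllithium 22 (not isolated), via cyclised alkyllithium 23 (not isolated)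
Conditions: t-BuLi (2.1 equiv), n-pentane/Et2O 3:2, −78 °C; warm to 20 °C, 1.5 h; −78 °C, 2-isopropoxy-4,4,5,5-tetramethyl-1,3,2-dioxaborolane, then 20 °C
Reagents that add atoms: 2-isopropoxy-4,4,5,5-tetramethyl-1,3,2-dioxaborolane, CC(C)OB1OC(C)(C)C(C)(C)O1
Why: lithium–iodine exchange (primary iodide far faster than the hindered equatorial bromide), then 5-exo-trig anionic cyclisation of the 5-hexenyllithium (Bailey carbolithiation); the two equatorial arms can only close to the trans-hydrindane, the vinyl CH2 turns away from the angular CH2–O so the new CH2 sits on the face of H-7a, and the primary alkyllithium is trapped by electrophilic borylation.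

Step 15
Reactants: 24 pinacol boronate of the bridged hydrindane; 6 (3S)-3-bromo-2-methyl-6-(tributylstannyl)hept-6-en-2-ol
Product: 29 (1S,4S)-4-bromo-3,3-dimethyl-1-[(bridged hydrindan-1-yl)methyl]cyclohexan-1-ol (hydrindane part as in 24), via dilithio alkoxide 25 (not isolated), via boronate complex 26 (not isolated), via triflated boronate complex 27 (not isolated), via tertiary boronic ester 28 (not isolated)
Conditions: 6 (1.2 equiv), MeLi (2.4 equiv), Et2O/THF 9:1, −78 to −50 °C; 24, −78 °C; Tf2O (1.25 equiv), −78 to −30 °C; then aq. NaOH, H2O2, 0 to 20 °C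
Reagents that add atoms: hydrogen peroxide, OO
Why: Proposed new method: the alkenyllithium from tin–lithium exchange adds to boronate 24, Tf2O triflates the tertiary lithium alkoxide, the β-bromine expels triflate, and the bromonium ion is attacked by the CH2 terminus of the vinyl boronate complex while the hydrindanylmethyl group shifts from boron to carbon anti to the new C–C bond (chair with Br and CH2R equatorial, boron axial), oxidation then replacing boron by OH with retention to give the cis-1,4 O/Br pattern; the closest known type is the electrophile-induced 1,2-metallate rearrangement of vinyl boronate complexes (Zweifel-type reactivity with carbon electrophiles) followed by boronate oxidation.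

Step 16
Reactants: 29 (1S,4S)-4-bromo-3,3-dimethyl-1-[(bridged hydrindan-1-yl)methyl]cyclohexan-1-ol
Product: 30 (1S,4S)-4-bromo-3,3-dimethyl-1-[(bridged hydrindan-1-yl)methyl]cyclohexyl acetate
Conditions: KN(SiMe3)2, THF, −78 °C; then Ac2O, −78 to 0 °C
Reagents that add atoms: acetic anhydride, CC(=O)OC(C)=O
Why: O-acylation of the potassium alkoxide of the only free hydroxyl group; the hindered equatorial bromides do not eliminate at −78 °C.

Step 17
Reactants: 30 (1S,4S)-4-bromo-3,3-dimethyl-1-[(bridged hydrindan-1-yl)methyl]cyclohexyl acetate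
Product: 31 bridged lactone acetate (30 with the ether CH2 oxidised to C=O, a 3a-carbonyl-O-7 γ-lactone; stereocentres as in 32)
Conditions: RuCl3·xH2O (5 mol %), NaIO4 (4 equiv), CCl4/MeCN/H2O, 20 °C
Reagents that add atoms: sodium periodate, [Na+].[O-]I(=O)(=O)=O
Why: RuO4 oxidation of an ether to a lactone (Sharpless RuCl3/NaIO4 protocol); the only ether α-C–H bonds are on the bridging CH2, because the other ether carbon is fully substituted.

Step 18
Reactants: 31 bridged lactone acetate
Product: 32 (1S,4S)-4-bromo-1-{[(1S,3aS,4S,7R,7aS)-4-bromo-7-hydroxy-3a-(hydroxymethyl)-7-methyloctahydro-1H-inden-1-yl]methyl}-3,3-dimethylcyclohexyl acetate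
Conditions: LiBH4 (2.5 equiv), THF, 0 to 20 °C, stopped at full lactone conversion
Reagents that add atoms: none
Why: chemoselective hydride reduction; the strained bridged γ-lactone is reduced faster than the tertiary, axial acetate (hindered like a tert-butyl ester), and acyl–oxygen cleavage leaves the axial C-7 oxygen and the CH2OH in the 1,3-diaxial arrangement fixed in step 11.

## Compound list

1 | 6-methylhept-5-en-2-one | CC(=O)CCC=C(C)C | starting material
2 | (R)-4-(3,3-dimethyloxiran-2-yl)butan-2-one | CC(=O)CC[C@H]1OC1(C)C | intermediate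
3 | lithium 4-[(2R)-3,3-dimethyloxiran-2-yl]but-1-en-2-olate | [Li+].[O-]C(=C)CC[C@H]1OC1(C)C | intermediate
4 | 4-[(2R)-3,3-dimethyloxiran-2-yl]but-1-en-2-yl trifluoromethanesulfonate | C=C(OS(=O)(=O)C(F)(F)F)CC[C@H]1OC1(C)C | intermediate
5 | tributyl{4-[(2R)-3,3-dimethyloxiran-2-yl]but-1-en-2-yl}stannane | C=C([Sn](CCCC)(CCCC)CCCC)CC[C@H]1OC1(C)C | intermediate
6 | (3S)-3-bromo-2-methyl-6-(tributylstannyl)hept-6-en-2-ol | C=C([Sn](CCCC)(CCCC)CCCC)CC[C@H](Br)C(C)(C)O | intermediate
7 | methyl (2E)-3,7-dimethylocta-2,6-dienoate | COC(=O)/C=C(\C)CCC=C(C)C | starting material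
8 | methyl (2E)-3-methyl-6-oxohex-2-enoate | COC(=O)/C=C(\C)CCC=O | intermediate
9 | methyl (2E)-6-hydroxy-3-methylhex-2-enoate | COC(=O)/C=C(\C)CCCO | intermediate
10 | methyl (2E)-6-iodo-3-methylhex-2-enoate | COC(=O)/C=C(\C)CCCI | intermediate
11 | [(4E)-6-methoxy-4-methyl-6-oxohex-4-en-1-yl]triphenylphosphonium iodide | COC(=O)/C=C(\C)CCC[P+](c1ccccc1)(c1ccccc1)c1ccccc1.[I-] | intermediate
12 | oxolan-3-one | O=C1CCOC1 | starting material
13 | methyl (2E)-3-methyl-6-(triphenyl-λ5-phosphanylidene)hex-2-enoate | COC(=O)/C=C(\C)CCC=P(c1ccccc1)(c1ccccc1)c1ccccc1 | intermediate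
14 | methyl (2E,6Z)-3-methyl-6-(oxolan-3-ylidene)hex-2-enoate | COC(=O)/C=C(\C)CC/C=C1/CCOC1 | intermediate
15 | methyl (2E)-3-methyl-5-[(2R,3S)-1,5-dioxaspiro[2.4]heptan-2-yl]pent-2-enoate | O1CC[C@@]2(C1)O[C@@H]2CC/C(C)=C/C(=O)OC | intermediate
16 | methyl (2E,6S)-6-bromo-6-[(3S)-3-hydroxyoxolan-3-yl]-3-methylhex-2-enoate | O1CC[C@](O)(C1)[C@@H](Br)CC/C(C)=C/C(=O)OC | intermediate
17 | tertiary triflate of 16 (same configurations) | O1CC[C@](OS(=O)(=O)C(F)(F)F)(C1)[C@@H](Br)CC/C(C)=C/C(=O)OC | intermediate
18 | tricyclic oxonium triflate (oxonium oxygen bound to the bridging CH2, to the CH2CH2 arm and to the methyl-bearing carbon; ring stereocentres as in 19) | C1C[C@]2(C[O+]13)[C@@H](Br)CC[C@]3(C)[C@H]2C(=O)OC.[O-]S(=O)(=O)C(F)(F)F | intermediate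
19 | methyl (1S,2S,5R,8S)-2-bromo-1-(2-iodoethyl)-5-methyl-6-oxabicyclo[3.2.1]octane-8-carboxylate | ICC[C@]1(CO2)[C@@H](Br)CC[C@]2(C)[C@H]1C(=O)OC | intermediate
20 | (1S,2S,5R,8S)-2-bromo-1-(2-iodoethyl)-5-methyl-6-oxabicyclo[3.2.1]octane-8-carbaldehyde | ICC[C@]1(CO2)[C@@H](Br)CC[C@]2(C)[C@H]1C=O | intermediate
21 | (1S,2S,5R,8S)-2-bromo-8-ethenyl-1-(2-iodoethyl)-5-methyl-6-oxabicyclo[3.2.1]octane | ICC[C@]1(CO2)[C@@H](Br)CC[C@]2(C)[C@H]1C=C | intermediate
22 | 2-lithioethyl analogue of 21 (iodine replaced by lithium; same configurations) | [Li]CC[C@]1(CO2)[C@@H](Br)CC[C@]2(C)[C@H]1C=C | intermediate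
23 | (bridged hydrindan-1-yl)methyllithium (trans ring fusion; CH2Li on the face of H-7a; centres as in 32) | [Li]C[C@@H]1CC[C@]2(CO3)[C@@H](Br)CC[C@]3(C)[C@@H]12 | intermediate
24 | 2-[(bridged hydrindan-1-yl)methyl]-4,4,5,5-tetramethyl-1,3,2-dioxaborolane (4-bromo-7-methyl hydrindane with the 3a-CH2–O–C7 bridge; centres as in 32) | CC1(C)OB(C[C@@H]2CC[C@]3(CO4)[C@@H](Br)CC[C@]4(C)[C@@H]23)OC1(C)C | intermediate
25 | dilithio species from 6 (lithium alkoxide and 2-lithioalkene; (S)-C–Br) | [Li+].[O-]C(C)(C)[C@@H](Br)CCC(=C)[Li] | intermediate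
26 | lithium vinyl boronate complex of 24 and 25 | [Li+].[Li+].[O-]C(C)(C)[C@@H](Br)CCC(=C)[B-]1(OC(C)(C)C(C)(C)O1)C[C@@H]2CC[C@]3(CO4)[C@@H](Br)CC[C@]4(C)[C@@H]23 | intermediate
27 | boronate complex 26 with the tertiary oxygen triflated | [Li+].FC(F)(F)S(=O)(=O)OC(C)(C)[C@@H](Br)CCC(=C)[B-]1(OC(C)(C)C(C)(C)O1)C[C@@H]2CC[C@]3(CO4)[C@@H](Br)CC[C@]4(C)[C@@H]23 | intermediate
28 | tertiary pinacol boronic ester (B(pin) axial in place of the ring-A oxygen of 29; Br and CH2R equatorial) | CC1(C)OB(OC1(C)C)[C@]2(C[C@@H]3CC[C@]4(CO5)[C@@H](Br)CC[C@]5(C)[C@@H]34)CC[C@H](Br)C(C)(C)C2 | intermediate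
29 | (1S,4S)-4-bromo-3,3-dimethyl-1-[(bridged hydrindan-1-yl)methyl]cyclohexan-1-ol | O[C@]1(C[C@@H]2CC[C@]3(CO4)[C@@H](Br)CC[C@]4(C)[C@@H]23)CC[C@H](Br)C(C)(C)C1 | intermediate
30 | (1S,4S)-4-bromo-3,3-dimethyl-1-[(bridged hydrindan-1-yl)methyl]cyclohexyl acetate | CC(=O)O[C@]1(C[C@@H]2CC[C@]3(CO4)[C@@H](Br)CC[C@]4(C)[C@@H]23)CC[C@H](Br)C(C)(C)C1 | intermediate
31 | bridged lactone acetate (3a-carbonyl-O-7 γ-lactone of 30) | CC(=O)O[C@]1(C[C@@H]2CC[C@]3(C(=O)O4)[C@@H](Br)CC[C@]4(C)[C@@H]23)CC[C@H](Br)C(C)(C)C1 | intermediate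
32 | (1S,4S)-4-bromo-1-{[(1S,3aS,4S,7R,7aS)-4-bromo-7-hydroxy-3a-(hydroxymethyl)-7-methyloctahydro-1H-inden-1-yl]methyl}-3,3-dimethylcyclohexyl acetate | CC(=O)O[C@]1(C[C@@H]2CC[C@]3(CO)[C@@H](Br)CC[C@@](C)(O)[C@@H]23)CC[C@H](Br)C(C)(C)C1 | target

## Step count and risks

Total step count: 18. Longest linear sequence: 14 steps (steps 5 to 18, from methyl geranate); the ring-A partner 6 takes 4 steps.

Step 11 (oxonium cascade). The conjugated enoate may be too weak a terminator, or the β-oxygenated cation may rearrange first. The fallback sets out from 16 and comes back at 20. iBu2AlH reduction of the enoate followed by Ac2O/pyridine gives the allylic acetate F1, whose non-conjugated olefin is a far better π-nucleophile. The same Tf2O/2,6-di-tert-butyl-4-methylpyridine treatment and Bu4NI quench then give the iodo acetate F2. iBu2AlH at −78 °C frees the iodo alcohol F3, and Dess–Martin periodinane oxidises it to aldehyde 20.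

Step 14 (anionic cyclisation next to a secondary bromide). t-BuLi may attack the C–Br bond, or the carbolithiation may be slow. The fallback sets out from 21 and comes back at 24. It replaces the organolithium by a radical chain: blue-light irradiation of 21 with bis(catecholato)diboron in DMF causes iodine abstraction, 5-exo radical cyclisation and borylation of the primary radical; pinacol/Et3N then gives 24 directly. This fallback makes no new compound (F0).

Step 15 (bromonium closure onto the vinyl boronate complex). Tf2O may attack the boronate complex instead of the alkoxide, or the axial boron may block the chair. The fallback sets out from 2 and 21 and comes back at 29. Epoxy ketone 2 is converted with LiN(iPr)2/Me3SiCl into the silyl enol ether F4. Li2NiBr4 opens it to the bromohydrin F5, and Me3SiOTf with 2,6-di-tert-butyl-4-methylpyridine closes ring A by intramolecular tert-alkylation of the enol silane to the ketone F6. The cyclised alkyllithium made from 21 as in step 14 is then added to F6 at −78 °C. Because the ring of F6 is conformationally mobile, 29 is formed together with its C-1 epimer and must be separated by chromatography.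

Further compounds
F1 | step 11 | (2E,6S)-6-bromo-6-[(3S)-3-hydroxyoxolan-3-yl]-3-methylhex-2-en-1-yl acetate | O1CC[C@](O)(C1)[C@@H](Br)CC/C(C)=C/COC(C)=O
F2 | step 11 | [(1S,2S,5R,8R)-2-bromo-1-(2-iodoethyl)-5-methyl-6-oxabicyclo[3.2.1]octan-8-yl]methyl acetate | ICC[C@]1(CO2)[C@@H](Br)CC[C@]2(C)[C@H]1COC(C)=O
F3 | step 11 | [(1S,2S,5R,8R)-2-bromo-1-(2-iodoethyl)-5-methyl-6-oxabicyclo[3.2.1]octan-8-yl]methanol | ICC[C@]1(CO2)[C@@H](Br)CC[C@]2(C)[C@H]1CO
F0 | step 14 | none | none
F4 | step 15 | {4-[(2R)-3,3-dimethyloxiran-2-yl]but-1-en-2-yl}oxy(trimethyl)silane | C=C(O[Si](C)(C)C)CC[C@H]1OC1(C)C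
F5 | step 15 | (3S)-3-bromo-2-methyl-6-[(trimethylsilyl)oxy]hept-6-en-2-ol | C=C(O[Si](C)(C)C)CC[C@H](Br)C(C)(C)O
F6 | step 15 | (4S)-4-bromo-3,3-dimethylcyclohexan-1-one | O=C1CC[C@H](Br)C(C)(C)C1
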